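## Retrosynthetic overview
1. The C12 methyl ester comes from allylic oxidation of a C7 isopropenyl group. The 1β-OH comes from axial hydride attack on a C1 ketone of the trans-decalin. Two silyl ethers are removed last.
2. Ring B is formed second. The C7–C8 bond is made by Lewis-acid carbonyl–ene closure of a C8 aldehyde onto the C7=C11 alkene of a ring-A keto aldehyde that already carries the 6-angelate.
3. C6–C7 comes from isobutenyl Grignard addition to a C6 aldehyde. C5–C6 and C9–C10 come from vinyl 1,4-addition and enolate alkylation of (R)-4-silyloxy-2,4-dimethylcyclohex-2-enone.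
4. That enone comes from 2,4-dimethylcyclohex-3-enone by asymmetric epoxidation and β-elimination. This sets C4, which relays to all other centres.
5. Ring A is formed first. It arises by a five-to-six ring expansion (1,2-vinyl shift) of 3-methyl-1-vinylcyclopent-2-enol, made from 3-methylcyclopentenone and vinylmagnesium bromide.

Assumption: the SMILES is read as methyl 6α-angeloyloxy-1β,4α,8α-trihydroxyeudesm-11(13)-en-12-oate, (1R,4R,5S,6S,7R,8S,10R). Eudesmane locants C1–C15 are used for all intermediates.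

## Route

Step 1
Reactants: 1 3-methylcyclopent-2-en-1-one; 2 vinylmagnesium bromide
Product: 3 (±)-3-methyl-1-vinylcyclopent-2-en-1-ol
Conditions: 2 (1.3 equiv), LaCl3·2LiCl (0.3 equiv), THF, −78 → 0 °C; aq NH4Cl/NaHCO3
Reagents that add atoms: none
Why: Grignard 1,2-addition, with the lanthanum salt suppressing enolisation; the carbinol centre is destroyed in step 2, so the racemate is used.

Step 2
Reactants: 3 (±)-3-methyl-1-vinylcyclopent-2-en-1-ol
Product: 4 (±)-2,4-dimethylcyclohex-3-en-1-one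
Conditions: chloro[N,N′-bis(3,5-di-tert-butylsalicylidene)ethane-1,2-diaminato]cobalt (5 mol %), PhSiH3 (10 mol %), PhH, 22 °C, Ar
Reagents that add atoms: none
Why: Proposed new method: a cobalt hydride formed from the trivalent cobalt salen chloride and PhSiH3 transfers H• to the terminal vinyl carbon (MHAT), the secondary radical closes 3-exo on the ring alkene to a bicyclo[3.1.0]hexyl tertiary radical, β-scission of the internal C1–C5 bond (driven by cyclopropane strain release and by the α-hydroxyalkyl radical formed) completes a 1,2-vinyl shift that enlarges the ring, and divalent cobalt takes H• back from the ketyl O–H (or the adjacent C–H) to release 4 and regenerate the hydride, so the step is a redox-neutral isomerisation that builds ring A with the C1 carbonyl, the C10 methyl and the C4(Me)=C5 alkene in place; the closest known reaction types are cobalt-salen MHAT alkene isomerisation/cycloisomerisation, radical 1,2-vinyl or aryl migration of allylic alcohols and the Dowd–Beckwith ring expansion.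

Step 3
Reactants: 4 (±)-2,4-dimethylcyclohex-3-en-1-one
Product: 6 (R)-4-hydroxy-2,4-dimethylcyclohex-2-en-1-one, via epoxy ketone 5 (not isolated)
Conditions: ent-Shi ketone (L-fructose-derived, 30 mol %), KHSO5 (as 2KHSO5·KHSO4·K2SO4), K2CO3, Bu4NHSO4, MeCN–(MeO)2CH2–aq Na2B4O7 buffer, 0 °C; then DBU (0.2 equiv), CH2Cl2, rt
Reagents that add atoms: potassium peroxymonosulfate, [K+].[O-]S(=O)(=O)OO
Why: Shi dioxirane epoxidation delivers oxygen through the spiro transition state to the α face of the trisubstituted alkene in both C2 epimers and sets C4 (R), and E1cB opening of the β,γ-epoxy ketone erases the labile C2 centre while keeping the C4–O bond.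

Step 4
Reactants: 6 (R)-4-hydroxy-2,4-dimethylcyclohex-2-en-1-one
Product: 7 (R)-2,4-dimethyl-4-(triethylsilyloxy)cyclohex-2-en-1-one
Conditions: Et3SiOTf, 2,6-lutidine, CH2Cl2, −78 → 0 °C
Reagents that add atoms: triethylsilyl trifluoromethanesulfonate, CC[Si](CC)(CC)OS(=O)(=O)C(F)(F)F
Why: Silyl triflate protection of the tertiary alcohol removes alkoxide-directed syn delivery in step 6 and provides a bulky α-face group.

Step 5
Reactants: 8 bromoacetyl bromide; 9 ethanethiol
Product: 10 S-ethyl 2-bromoethanethioate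
Conditions: pyridine, CH2Cl2, −20 °C
Reagents that add atoms: none
Why: Acylation of the thiol (Schotten–Baumann type); the acyl bromide reacts far faster than the α-bromide.

Step 6
Reactants: 7 (R)-2,4-dimethyl-4-(triethylsilyloxy)cyclohex-2-en-1-one; 2 vinylmagnesium bromide; 10 S-ethyl 2-bromoethanethioate
Product: 12 S-ethyl 2-[(1R,2R,3R)-2-ethenyl-1,3-dimethyl-6-oxo-3-(triethylsilyloxy)cyclohexyl]ethanethioate, via magnesium enolate 11 (not isolated)
Conditions: 2 (1.2 equiv), CuBr·SMe2 (20 mol %), LiCl (40 mol %), THF, −78 → −30 °C; then 10 (2 equiv), DMPU, −30 → 0 °C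
Reagents that add atoms: none
Why: Copper-catalysed 1,4-addition followed by enolate alkylation, in which axial attack anti to the pseudo-axial 4α-OSiEt3 places the vinyl group β (5α-H) and the electrophile then enters anti to that vinyl group, giving C10 with α-CH2C(O)SEt and β-CH3 (the trans ring-fusion pattern).

Step 7
Reactants: 12 S-ethyl 2-[(1R,2R,3R)-2-ethenyl-1,3-dimethyl-6-oxo-3-(triethylsilyloxy)cyclohexyl]ethanethioate
Product: 14 S-ethyl 2-[(1R,2R,3R)-2-formyl-1,3-dimethyl-6-oxo-3-(triethylsilyloxy)cyclohexyl]ethanethioate, via ozonide 13 (not isolated)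
Conditions: O3, CH2Cl2, −78 °C; PPh3, −78 °C → rt
Reagents that add atoms: ozone, [O-][O+]=O
Why: Ozonolysis with neutral reductive work-up cleaves the only alkene to the C6 aldehyde without epimerising C5; thioester, ketone and silyl ether are inert.

Step 8
Reactants: 14 S-ethyl 2-[(1R,2R,3R)-2-formyl-1,3-dimethyl-6-oxo-3-(triethylsilyloxy)cyclohexyl]ethanethioate; 15 2-methylprop-1-enylmagnesium bromide; 16 angelic acid, (Z)-2-methylbut-2-enoic acid
Product: 19 (1S)-1-[(1S,2R,6R)-2-(2-ethylsulfanyl-2-oxoethyl)-2,6-dimethyl-3-oxo-6-(triethylsilyloxy)cyclohexyl]-3-methylbut-2-en-1-yl (Z)-2-methylbut-2-enoate, via magnesium alkoxide 17 (not isolated), via mixed anhydride 18 (not isolated)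
Conditions: 15 (1.2 equiv), THF, −78 °C; then 18 [from 16, 2,4,6-Cl3C6H2COCl, Et3N, PhMe, rt], −78 → 0 °C
Reagents that add atoms: none
Why: Chemoselective Grignard 1,2-addition under Felkin-type control (the formyl H lies between the two axial methyl groups, C=O eclipses C5–H, and attack from the side remote from 4α-OSiEt3 gives 6S), and the alkoxide is acylated with a Yamaguchi-type mixed anhydride at low temperature, which avoids Z to E isomerisation and fixes the ester on O6 before any other secondary hydroxyl exists.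

Step 9
Reactants: 19 angelate thioester
Product: 20 (1S)-1-[(1S,2R,6R)-2,6-dimethyl-3-oxo-2-(2-oxoethyl)-6-(triethylsilyloxy)cyclohexyl]-3-methylbut-2-en-1-yl (Z)-2-methylbut-2-enoate
Conditions: Et3SiH, Pd/C (10 wt %, 5 mol % Pd), acetone, rt
Reagents that add atoms: none
Why: Fukuyama reduction (zerovalent palladium inserts into the C–S bond and the silane delivers hydride) gives the C8 aldehyde under neutral conditions that leave the C1 ketone, the angelate and the trisubstituted alkene untouched.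

Step 10
Reactants: 20 keto aldehyde angelate
Product: 22 6α-angeloyloxy-4α,8α-bis(triethylsilyloxy)eudesm-11(13)-en-1-one, via 8α-alcohol 21 (not isolated)
Conditions: Sc(OTf)3 (10 mol %), CH2Cl2, −78 → −40 °C; then 2,6-lutidine, Et3SiOTf, −40 → 0 °C
Reagents that add atoms: triethylsilyl trifluoromethanesulfonate, CC[Si](CC)(CC)OS(=O)(=O)C(F)(F)F
Why: Lewis-acid carbonyl–ene cyclisation of the citronellal-to-isopulegol type closes ring B through a chair in which the two trans-diequatorial chains, the 6-ester, the new isopropenyl group and the new oxygen are all equatorial (7α-H, 8α-O), and in-flask silylation blocks O8 against later lactol or lactone formation.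

Step 11
Reactants: 22 6α-angeloyloxy-4α,8α-bis(triethylsilyloxy)eudesm-11(13)-en-1-one
Product: 25 6α-angeloyloxy-4α,8α-bis(triethylsilyloxy)eudesm-11(13)-ene-1β,12-diol, via keto allylic alcohol 23 (not isolated), via keto enal 24 (not isolated)
Conditions: SeO2 (30 mol %), t-BuOOH, CH2Cl2, 0 °C → rt; then MeOH, CeCl3·7H2O, NaBH4, −20 °C
Reagents that add atoms: tert-butyl hydroperoxide, CC(C)(C)OO
Why: Catalytic SeO2 allylic hydroxylation attacks the methyl group of the electron-rich 1,1-disubstituted alkene (the angelate alkene is electron-poor), and Luche reduction returns over-oxidised enal to the alcohol and delivers hydride axially from the α face of the rigid C1 ketone (β face blocked by the C10 methyl), giving the equatorial 1β-OH.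

Step 12
Reactants: 25 6α-angeloyloxy-4α,8α-bis(triethylsilyloxy)eudesm-11(13)-ene-1β,12-diol
Product: 28 methyl 6α-angeloyloxy-1β-hydroxy-4α,8α-bis(triethylsilyloxy)eudesm-11(13)-en-12-oate, via hydroxy enal 26 (not isolated), via carboxylic acid 27 (not isolated)
Conditions: TEMPO (20 mol %), PhI(OAc)2, MeCN–pH 7 buffer, 0 °C → rt; then Me3SiCHN2, PhMe–MeOH, 0 °C
Reagents that add atoms: water, O; (trimethylsilyl)diazomethane, C[Si](C)(C)C=[N+]=[N-]
Why: Oxoammonium (TEMPO/hypervalent iodine) oxidation is selective for the primary allylic alcohol over the hindered neopentyl-type 1β-OH, and diazoalkane esterification is neutral, so neither Michael addition nor angelate isomerisation occurs.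

Step 13
Reactants: 28 methyl 6α-angeloyloxy-1β-hydroxy-4α,8α-bis(triethylsilyloxy)eudesm-11(13)-en-12-oate
Product: 29 methyl 6α-angeloyloxy-1β,4α,8α-trihydroxyeudesm-11(13)-en-12-oate (target)
Conditions: HF·pyridine, pyridine, THF, 0 °C → rt
Reagents that add atoms: none
Why: Buffered fluoride desilylation frees O4 and O8 without the acid or base that would close the 8,12-lactone, move the acyl group or isomerise the angelate.

## Compound list
1 | 3-methylcyclopent-2-en-1-one | CC1=CC(=O)CC1 | starting material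
2 | vinylmagnesium bromide | C=C[Mg]Br | starting material
3 | (±)-3-methyl-1-vinylcyclopent-2-en-1-ol | C=CC1(O)C=C(C)CC1 | intermediate
4 | (±)-2,4-dimethylcyclohex-3-en-1-one | CC1C=C(C)CCC1=O | intermediate
5 | (3S,4R)-3,4-epoxy-2,4-dimethylcyclohexan-1-one (C2 epimers, oxirane on the α face) | O=C1CC[C@@]2(C)O[C@H]2C1C | intermediate
6 | (R)-4-hydroxy-2,4-dimethylcyclohex-2-en-1-one | O=C1CC[C@@](C)(O)C=C1C | intermediate
7 | (R)-2,4-dimethyl-4-(triethylsilyloxy)cyclohex-2-en-1-one | O=C1CC[C@@](C)(O[Si](CC)(CC)CC)C=C1C | intermediate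
8 | bromoacetyl bromide | BrCC(=O)Br | starting material
9 | ethanethiol | CCS | starting material
10 | S-ethyl 2-bromoethanethioate | CCSC(=O)CBr | intermediate
11 | bromomagnesium C1=C10 enolate of (3R,4R)-3-ethenyl-2,4-dimethyl-4-(triethylsilyloxy)cyclohexanone | C=C[C@@H]1C(C)=C(O[Mg]Br)CC[C@@]1(C)O[Si](CC)(CC)CC | intermediate
12 | S-ethyl 2-[(1R,2R,3R)-2-ethenyl-1,3-dimethyl-6-oxo-3-(triethylsilyloxy)cyclohexyl]ethanethioate (10β-Me, 5β-vinyl, 4α-OSiEt3) | C=C[C@@H]1[C@@](C)(CC(=O)SCC)C(=O)CC[C@@]1(C)O[Si](CC)(CC)CC | intermediate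
13 | 1,2,4-trioxolane (secondary ozonide) of 12 | C1OC(OO1)[C@@H]2[C@@](C)(CC(=O)SCC)C(=O)CC[C@@]2(C)O[Si](CC)(CC)CC | intermediate
14 | S-ethyl 2-[(1R,2R,3R)-2-formyl-1,3-dimethyl-6-oxo-3-(triethylsilyloxy)cyclohexyl]ethanethioate | O=C[C@@H]1[C@@](C)(CC(=O)SCC)C(=O)CC[C@@]1(C)O[Si](CC)(CC)CC | intermediate
15 | 2-methylprop-1-enylmagnesium bromide | CC(C)=C[Mg]Br | starting material
16 | angelic acid, (Z)-2-methylbut-2-enoic acid | C/C=C(/C)C(=O)O | starting material
17 | bromomagnesium alkoxide of the (6S)-allylic alcohol | CC(C)=C[C@H](O[Mg]Br)[C@@H]1[C@@](C)(CC(=O)SCC)C(=O)CC[C@@]1(C)O[Si](CC)(CC)CC | intermediate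
18 | angelic 2,4,6-trichlorobenzoic anhydride | C/C=C(/C)C(=O)OC(=O)c1c(Cl)cc(Cl)cc1Cl | intermediate
19 | (1S)-1-[(1S,2R,6R)-2-(2-ethylsulfanyl-2-oxoethyl)-2,6-dimethyl-3-oxo-6-(triethylsilyloxy)cyclohexyl]-3-methylbut-2-en-1-yl (Z)-2-methylbut-2-enoate | CC(C)=C[C@H](OC(=O)/C(C)=C\C)[C@@H]1[C@@](C)(CC(=O)SCC)C(=O)CC[C@@]1(C)O[Si](CC)(CC)CC | intermediate
20 | (1S)-1-[(1S,2R,6R)-2,6-dimethyl-3-oxo-2-(2-oxoethyl)-6-(triethylsilyloxy)cyclohexyl]-3-methylbut-2-en-1-yl (Z)-2-methylbut-2-enoate | CC(C)=C[C@H](OC(=O)/C(C)=C\C)[C@@H]1[C@@](C)(CC=O)C(=O)CC[C@@]1(C)O[Si](CC)(CC)CC | intermediate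
21 | 6α-angeloyloxy-8α-hydroxy-4α-(triethylsilyloxy)eudesm-11(13)-en-1-one (5αH, 7αH, 10β-Me) | C=C(C)[C@H]1[C@H](OC(=O)/C(C)=C\C)[C@@H]2[C@@](C)(C[C@@H]1O)C(=O)CC[C@@]2(C)O[Si](CC)(CC)CC | intermediate
22 | 6α-angeloyloxy-4α,8α-bis(triethylsilyloxy)eudesm-11(13)-en-1-one | C=C(C)[C@H]1[C@H](OC(=O)/C(C)=C\C)[C@@H]2[C@@](C)(C[C@@H]1O[Si](CC)(CC)CC)C(=O)CC[C@@]2(C)O[Si](CC)(CC)CC | intermediate
23 | 6α-angeloyloxy-12-hydroxy-4α,8α-bis(triethylsilyloxy)eudesm-11(13)-en-1-one | C=C(CO)[C@H]1[C@H](OC(=O)/C(C)=C\C)[C@@H]2[C@@](C)(C[C@@H]1O[Si](CC)(CC)CC)C(=O)CC[C@@]2(C)O[Si](CC)(CC)CC | intermediate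
24 | 6α-angeloyloxy-1-oxo-4α,8α-bis(triethylsilyloxy)eudesm-11(13)-en-12-al | C=C(C=O)[C@H]1[C@H](OC(=O)/C(C)=C\C)[C@@H]2[C@@](C)(C[C@@H]1O[Si](CC)(CC)CC)C(=O)CC[C@@]2(C)O[Si](CC)(CC)CC | intermediate
25 | 6α-angeloyloxy-4α,8α-bis(triethylsilyloxy)eudesm-11(13)-ene-1β,12-diol | C=C(CO)[C@H]1[C@H](OC(=O)/C(C)=C\C)[C@@H]2[C@@](C)(C[C@@H]1O[Si](CC)(CC)CC)[C@H](O)CC[C@@]2(C)O[Si](CC)(CC)CC | intermediate
26 | 6α-angeloyloxy-1β-hydroxy-4α,8α-bis(triethylsilyloxy)eudesm-11(13)-en-12-al | C=C(C=O)[C@H]1[C@H](OC(=O)/C(C)=C\C)[C@@H]2[C@@](C)(C[C@@H]1O[Si](CC)(CC)CC)[C@H](O)CC[C@@]2(C)O[Si](CC)(CC)CC | intermediate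
27 | 6α-angeloyloxy-1β-hydroxy-4α,8α-bis(triethylsilyloxy)eudesm-11(13)-en-12-oic acid | C=C(C(=O)O)[C@H]1[C@H](OC(=O)/C(C)=C\C)[C@@H]2[C@@](C)(C[C@@H]1O[Si](CC)(CC)CC)[C@H](O)CC[C@@]2(C)O[Si](CC)(CC)CC | intermediate
28 | methyl 6α-angeloyloxy-1β-hydroxy-4α,8α-bis(triethylsilyloxy)eudesm-11(13)-en-12-oate | C=C(C(=O)OC)[C@H]1[C@H](OC(=O)/C(C)=C\C)[C@@H]2[C@@](C)(C[C@@H]1O[Si](CC)(CC)CC)[C@H](O)CC[C@@]2(C)O[Si](CC)(CC)CC | intermediate
29 | methyl 6α-angeloyloxy-1β,4α,8α-trihydroxyeudesm-11(13)-en-12-oate, (1R,4R,5S,6S,7R,8S,10R) | C=C(C(=O)OC)[C@H]1[C@H](OC(=O)/C(C)=C\C)[C@@H]2[C@@](C)(C[C@@H]1O)[C@H](O)CC[C@@]2(C)O | target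

## Step count and risks
- **Total step count:** 13.
- **Longest linear sequence:** 12 (steps 1–4 and 6–13).

**Step 2, the proposed ring expansion.**
- Risks: the bicyclo[3.1.0]hexyl radical may only reopen its external bond. The cobalt hydride may also attack the ring alkene, or move the alkene of 4.
- Fallback with known chemistry, setting out from 1 and returning at 4:
  - 1,1-Dibromoethane is lithiated with LDA at −95 °C and added to 1. This gives 1-(1,1-dibromoethyl)-3-methylcyclopent-2-en-1-ol F1.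
  - Two equivalents of n-BuLi (THF, −78 → 0 °C) convert it into the dilithio β-oxido carbenoid F2.
  - The alkenyl carbon of F2 migrates with loss of bromide (β-oxido carbenoid ring enlargement). This gives the ring-enlarged lithium dienolate F3.
  - Kinetic α-protonation with aqueous NH4Cl gives 4.

**Step 6, the 1,4-addition and alkylation.**
- Risks: the β-carbon lies between a quaternary carbon and an α-methyl group. The thioester electrophile may be attacked by organocopper species, and the facial bias rests on OSiEt3 against CH3.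
- Fallback setting out from 7 and returning at 20:
  - The same enolate 11 is trapped with the far more reactive allyl bromide. This gives (2R,3R,4R)-3-ethenyl-2,4-dimethyl-2-(prop-2-enyl)-4-(triethylsilyloxy)cyclohexanone F4.
  - Exhaustive ozonolysis (O3, then PPh3) gives the C6,C8-dialdehyde F5.
  - Only the unhindered C8 aldehyde is acetalised (HC(OMe)3, CeCl3·7H2O cat., MeOH, 0 °C). This gives the C8 dimethyl acetal aldehyde F6.
  - Addition of 15 followed by 18, as in step 8, gives the angelate acetal F7.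
  - LiBF4 in wet MeCN releases aldehyde 20.

**Step 10, the ene closure.**
- Risks: the allylic angelate lowers the nucleophilicity of the alkene and can ionise on the Lewis acid.
- Fallback setting out from 14 and returning at 22, in which acylation is postponed so that the ene partner is an allylic silyl ether:
  - Compound 14 is treated with 15 and the alkoxide is quenched with Me3SiCl. This gives the 6-O-trimethylsilyl thioester F8.
  - Fukuyama reduction gives the 6-O-trimethylsilyl keto aldehyde F9.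
  - Sc(OTf)3 ene closure and in-flask Et3SiOTf silylation give 6α-(trimethylsilyloxy)-4α,8α-bis(triethylsilyloxy)eudesm-11(13)-en-1-one F10.
  - Citric acid in MeOH at 0 °C removes only the trimethylsilyl group. This gives 6α-hydroxy-4α,8α-bis(triethylsilyloxy)eudesm-11(13)-en-1-one F11.
  - LiHMDS followed by 18 acylates O6 to give 22.

## Further compounds
F1 | step 2 | 1-(1,1-dibromoethyl)-3-methylcyclopent-2-en-1-ol | CC1=CC(O)(CC1)C(C)(Br)Br
F2 | step 2 | dilithio β-oxido carbenoid of F1 | CC1=CC(O[Li])(CC1)C(C)(Br)[Li]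
F3 | step 2 | lithium dienolate of 2,4-dimethylcyclohex-3-en-1-one | CC1=CC(C)=C(O[Li])CC1
F4 | step 6 | (2R,3R,4R)-3-ethenyl-2,4-dimethyl-2-(prop-2-enyl)-4-(triethylsilyloxy)cyclohexanone | C=C[C@@H]1[C@@](C)(CC=C)C(=O)CC[C@@]1(C)O[Si](CC)(CC)CC
F5 | step 6 | C6,C8-dialdehyde: 2-formyl-1,3-dimethyl-6-oxo-3-(triethylsilyloxy)cyclohexylacetaldehyde | O=C[C@@H]1[C@@](C)(CC=O)C(=O)CC[C@@]1(C)O[Si](CC)(CC)CC
F6 | step 6 | C8 dimethyl acetal of F5 (C6 aldehyde free) | O=C[C@@H]1[C@@](C)(CC(OC)OC)C(=O)CC[C@@]1(C)O[Si](CC)(CC)CC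
F7 | step 6 | (6S)-angelate carrying the C8 dimethyl acetal | CC(C)=C[C@H](OC(=O)/C(C)=C\C)[C@@H]1[C@@](C)(CC(OC)OC)C(=O)CC[C@@]1(C)O[Si](CC)(CC)CC
F8 | step 10 | 6-O-trimethylsilyl thioester | CC(C)=C[C@H](O[Si](C)(C)C)[C@@H]1[C@@](C)(CC(=O)SCC)C(=O)CC[C@@]1(C)O[Si](CC)(CC)CC
F9 | step 10 | 6-O-trimethylsilyl keto aldehyde | CC(C)=C[C@H](O[Si](C)(C)C)[C@@H]1[C@@](C)(CC=O)C(=O)CC[C@@]1(C)O[Si](CC)(CC)CC
F10 | step 10 | 6α-(trimethylsilyloxy)-4α,8α-bis(triethylsilyloxy)eudesm-11(13)-en-1-one | C=C(C)[C@H]1[C@H](O[Si](C)(C)C)[C@@H]2[C@@](C)(C[C@@H]1O[Si](CC)(CC)CC)C(=O)CC[C@@]2(C)O[Si](CC)(CC)CC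
F11 | step 10 | 6α-hydroxy-4α,8α-bis(triethylsilyloxy)eudesm-11(13)-en-1-one | C=C(C)[C@H]1[C@H](O)[C@@H]2[C@@](C)(C[C@@H]1O[Si](CC)(CC)CC)C(=O)CC[C@@]2(C)O[Si](CC)(CC)CC
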